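**Retrosynthetic overview**
1. The target is (2S)-7,2',4'-trihydroxy-6,8-diprenylflavanone; the last step only removes three phenolic silyl ethers from the protected flavanone 14.
2. Key disconnection: bond C2–C3 of ring C. The unit O1–C2(aryl)–C3H2–C4=O is a β-aryloxy ketone: C2 carries both the ring oxygen O1 and the 2,4-dioxygenated ring B, so it can be a doubly stabilised oxocarbenium carbon, and C3 is the α-carbon (enol carbon) of the ring-A aryl ketone.
3. This oxocarbenium/enol pair is stored as the isomeric six-membered vinyl acetal 12, a 2-aryl-4-methylidene-4H-1,3-benzodioxine in which C2 is bound to the C4 oxygen instead of C3. A chiral Brønsted acid isomerises it to the flavanone (asymmetric Petasis–Ferrier rearrangement), closing ring C and setting C2 in one operation.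
4. The vinyl acetal comes from a salicylic acid (7) and an aldehyde (9): silyl acetalization to a 1,3-benzodioxin-4-one (a temporary ring), then Petasis methylenation.
5. Ring A comes from methyl 2,4-dihydroxybenzoate by 3,5-dibromination and double linear-selective Negishi prenylation. Order of ring formation: temporary dioxinone ring (step 7), then ring C (step 9); rings A and B are bought.

Key step: step 9

Remark: 11 and 12 are racemic at the acetal carbon, which is harmless because step 9 erases this centre; the chiral acid's sense of induction is to be established in a test reaction. TBS = tert-butyldimethylsilyl, prenyl = 3-methylbut-2-en-1-yl.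

**Step 1**
Reactants: 1 methyl 2,4-dihydroxybenzoate
Product: 2 methyl 3,5-dibromo-2,4-dihydroxybenzoate
Conditions: Br2 (2.1 equiv), AcOH, rt
Reagents that add atoms: bromine, BrBr
Why: Electrophilic aromatic bromination should go only to C3 and C5, the positions ortho/para to both hydroxyl groups, while C6 is meta to both and stays free.

**Step 2**
Reactants: 2 methyl 3,5-dibromo-2,4-dihydroxybenzoate
Product: 3 methyl 3,5-dibromo-2,4-bis(TBS-oxy)benzoate
Conditions: TBSOTf (2.5 equiv), 2,6-lutidine, CH2Cl2, 0 °C to rt
Reagents that add atoms: tert-butyldimethylsilyl trifluoromethanesulfonate, CC(C)(C)[Si](C)(C)OS(=O)(=O)C(F)(F)F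
Why: O-Silylation with the silyl triflate is strong enough for the hindered, hydrogen-bonded 2-OH and the acidic 4-OH, and masks both phenols so that they cannot quench the allylzinc reagent of step 3.

**Step 3**
Reactants: 3 methyl 3,5-dibromo-2,4-bis(TBS-oxy)benzoate
Product: 4 methyl 2,4-bis(TBS-oxy)-3,5-diprenylbenzoate
Conditions: prenylzinc bromide (2.6 equiv; from prenyl bromide, Zn dust, LiCl, THF, 0 °C), Pd(OAc)2 (4 mol %), CPhos (2-dicyclohexylphosphino-2',6'-bis(dimethylamino)biphenyl, 8 mol %), THF, rt
Reagents that add atoms: 3-methylbut-2-enylzinc bromide, CC(C)=CC[Zn]Br (made in the flask from prenyl bromide, CC(C)=CCBr, and zinc)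
Why: Double Negishi coupling; with CPhos on zerovalent palladium, reductive elimination from the α-bound prenylpalladium aryl is fast, so the linear prenyl group should form at both C–Br bonds instead of the reverse-prenyl isomer, and the ester and silyl ethers are inert to the organozinc at rt.

**Step 4**
Reactants: 4 methyl 2,4-bis(TBS-oxy)-3,5-diprenylbenzoate
Product: 5 2,4-dihydroxy-3,5-diprenylbenzoic acid
Conditions: KOH (excess), MeOH/THF/H2O, 60 °C; then 1 M HCl, 0 °C, to pH 3
Reagents that add atoms: potassium hydroxide, [K+].[OH-]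
Why: Saponification of the methyl ester, in which hydroxide also cleaves both aryl silyl ethers (wanted, because the 2-OH and the acid must be free for step 7), while the prenyl alkenes are inert to base and the cold, brief acidification avoids chroman formation and decarboxylation.

**Step 5**
Reactants: 5 2,4-dihydroxy-3,5-diprenylbenzoic acid
Product: 7 4-(TBS-oxy)-2-hydroxy-3,5-diprenylbenzoic acid, via silyl ester 6 (not isolated)
Conditions: TBSCl (2.2 equiv), imidazole, DMF, rt; then AcOH/THF/H2O, rt
Reagents that add atoms: tert-butyldimethylsilyl chloride, CC(C)(C)[Si](C)(C)Cl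
Why: Silylation should take the carboxylic acid and the 4-OH but not the 2-OH, which is tied up in a hydrogen bond to the carbonyl group, and the silyl ester of 6 is then hydrolysed selectively by aqueous acetic acid, which leaves the aryl silyl ether.

**Step 6**
Reactants: 8 2,4-dihydroxybenzaldehyde
Product: 9 2,4-bis(TBS-oxy)benzaldehyde
Conditions: TBSCl (2.3 equiv), imidazole, DMF, rt
Reagents that add atoms: tert-butyldimethylsilyl chloride, CC(C)(C)[Si](C)(C)Cl
Why: Standard phenol silylation; silyl groups are chosen for ring B because they survive steps 7 to 9, keep the ring electron-rich, and leave in step 10 without strong acid or base.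

**Step 7**
Reactants: 7 4-(TBS-oxy)-2-hydroxy-3,5-diprenylbenzoic acid; 9 2,4-bis(TBS-oxy)benzaldehyde
Product: 11 racemic 2-[2,4-bis(TBS-oxy)phenyl]-7-(TBS-oxy)-6,8-diprenyl-4H-1,3-benzodioxin-4-one, via bis-trimethylsilyl derivative 10 (not isolated)
Conditions: (Me3Si)2NH, CH2Cl2, 40 °C, then evaporation; 9, TMSOTf (10 mol %), CH2Cl2, −78 °C; Et3N quench
Reagents that add atoms: none
Why: Noyori-type silyl acetalization (the TMSOTf-catalysed condensation of a bis-silylated hydroxy acid with an aldehyde that gives 1,3-dioxan-4-ones) should close the dioxinone ring at low temperature, driven by formation of hexamethyldisiloxane; the acetal carbon forms as a racemate, which does not matter.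

**Step 8**
Reactants: 11 racemic 2-[2,4-bis(TBS-oxy)phenyl]-7-(TBS-oxy)-6,8-diprenyl-4H-1,3-benzodioxin-4-one
Product: 12 racemic 2-[2,4-bis(TBS-oxy)phenyl]-7-(TBS-oxy)-4-methylidene-6,8-diprenyl-4H-1,3-benzodioxine
Conditions: Cp2TiMe2 (2.5 equiv), toluene, 65 °C, dark; filtration through basic alumina (pentane, 1% Et3N)
Reagents that add atoms: dimethyltitanocene Cp2TiMe2, [CH3-].[CH3-].[Ti+4].c1cc[cH-]c1.c1cc[cH-]c1
Why: Petasis methylenation: Cp2Ti=CH2 formed on heating should convert the lactone carbonyl into the exocyclic enol ether through an oxatitanacyclobutane under non-acidic, non-basic conditions, as in the standard entry to Petasis–Ferrier substrates, and silyl ethers and trisubstituted alkenes are tolerated.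

**Step 9**
Reactants: 12 racemic 2-[2,4-bis(TBS-oxy)phenyl]-7-(TBS-oxy)-4-methylidene-6,8-diprenyl-4H-1,3-benzodioxine
Product: 14 (2S)-2-[2,4-bis(TBS-oxy)phenyl]-7-(TBS-oxy)-6,8-diprenylchroman-4-one, via oxocarbenium enol ion pair 13 (not isolated)
Conditions: 3,3'-bis(2,4,6-triisopropylphenyl)-1,1'-binaphthyl-2,2'-diyl N-(trifluoromethylsulfonyl)phosphoramide (5 mol %, antipode giving the (2S) product), toluene, 4 Å molecular sieves, −40 °C; Et3N quench
Reagents that add atoms: none
Why: Proposed new method: the acid protonates the enol-ether oxygen O3 of 12 and the C2–O3 bond ionises, because C2 is stabilised by O1 and by the ortho/para-silyloxy ring B, to give the tethered O-aryl oxocarbenium/enol pair 13 hydrogen-bonded to the chiral phosphoramide anion; the enol carbon then adds to the oxocarbenium carbon to form C2–C3, and loss of the proton from the C4 oxygen returns the catalyst. The closest known reactions are the Lewis-acid Petasis–Ferrier rearrangement of 4-methylene-1,3-dioxanes to tetrahydropyran-4-ones and the chiral-phosphoric-acid-catalysed aza-Petasis–Ferrier and related rearrangements of hemiaminal vinyl ethers and cyclic vinyl acetals, which run through the same ion-pair recombination; new here are the benzo-fused six-membered vinyl acetal and the enantioconvergent use of a racemic acetal. Ring C closes in a 6-(enolendo)-endo-trig mode while the dioxine ring opens, a geometry also used by the aza counterpart (iminium plus ortho-acyl enol closing to 2-aryl-2,3-dihydroquinolin-4-ones). The acetal stereocentre of 12 is erased on ionisation, and the new C2 centre should be set by the chiral counter-anion alone, which shields one face of the planar oxocarbenium while binding the enol OH. The step needs C- over O-recombination (O-return only regenerates 12), ionisation of the acetal in preference to protonation of the prenyl alkenes, and exclusion of water; the low temperature, the sieves, the 7-O-silyl group (no free phenol next to a prenyl group) and the strong stabilisation of the C2 cation should secure this, and protonation at the enol-ether carbon would fragment to the same C2 cation.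

**Step 10**
Reactants: 14 (2S)-2-[2,4-bis(TBS-oxy)phenyl]-7-(TBS-oxy)-6,8-diprenylchroman-4-one
Product: 15 (2S)-2-(2,4-dihydroxyphenyl)-7-hydroxy-6,8-diprenylchroman-4-one (target)
Conditions: Bu4NF/AcOH (1:1, 3.5 equiv each), THF, 0 °C
Reagents that add atoms: none
Why: Fluoride-mediated desilylation buffered by acetic acid should remove all three aryl silyl ethers without generating a free 4'-phenoxide, which could open ring C through a quinone methide and racemise C2; the prenyl groups and the ketone are untouched.

**Compound list**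
1 | methyl 2,4-dihydroxybenzoate | COC(=O)c1ccc(O)cc1O | starting material
2 | methyl 3,5-dibromo-2,4-dihydroxybenzoate | COC(=O)c1cc(Br)c(O)c(Br)c1O | intermediate
3 | methyl 3,5-dibromo-2,4-bis(tert-butyldimethylsilyloxy)benzoate | COC(=O)c1cc(Br)c(O[Si](C)(C)C(C)(C)C)c(Br)c1O[Si](C)(C)C(C)(C)C | intermediate
4 | methyl 2,4-bis(tert-butyldimethylsilyloxy)-3,5-bis(3-methylbut-2-en-1-yl)benzoate | COC(=O)c1cc(CC=C(C)C)c(O[Si](C)(C)C(C)(C)C)c(CC=C(C)C)c1O[Si](C)(C)C(C)(C)C | intermediate
5 | 2,4-dihydroxy-3,5-bis(3-methylbut-2-en-1-yl)benzoic acid | OC(=O)c1cc(CC=C(C)C)c(O)c(CC=C(C)C)c1O | intermediate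
6 | tert-butyldimethylsilyl 4-(tert-butyldimethylsilyloxy)-2-hydroxy-3,5-bis(3-methylbut-2-en-1-yl)benzoate | CC(C)(C)[Si](C)(C)OC(=O)c1cc(CC=C(C)C)c(O[Si](C)(C)C(C)(C)C)c(CC=C(C)C)c1O | intermediate
7 | 4-(tert-butyldimethylsilyloxy)-2-hydroxy-3,5-bis(3-methylbut-2-en-1-yl)benzoic acid | OC(=O)c1cc(CC=C(C)C)c(O[Si](C)(C)C(C)(C)C)c(CC=C(C)C)c1O | intermediate
8 | 2,4-dihydroxybenzaldehyde | O=Cc1ccc(O)cc1O | starting material
9 | 2,4-bis(tert-butyldimethylsilyloxy)benzaldehyde | O=Cc1ccc(O[Si](C)(C)C(C)(C)C)cc1O[Si](C)(C)C(C)(C)C | intermediate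
10 | trimethylsilyl 4-(tert-butyldimethylsilyloxy)-3,5-bis(3-methylbut-2-en-1-yl)-2-(trimethylsilyloxy)benzoate | C[Si](C)(C)OC(=O)c1cc(CC=C(C)C)c(O[Si](C)(C)C(C)(C)C)c(CC=C(C)C)c1O[Si](C)(C)C | intermediate
11 | racemic 2-[2,4-bis(tert-butyldimethylsilyloxy)phenyl]-7-(tert-butyldimethylsilyloxy)-6,8-bis(3-methylbut-2-en-1-yl)-4H-1,3-benzodioxin-4-one | CC(C)=CCc1cc2c(c(CC=C(C)C)c1O[Si](C)(C)C(C)(C)C)OC(c1ccc(O[Si](C)(C)C(C)(C)C)cc1O[Si](C)(C)C(C)(C)C)OC2=O | intermediate
12 | racemic 2-[2,4-bis(tert-butyldimethylsilyloxy)phenyl]-7-(tert-butyldimethylsilyloxy)-4-methylidene-6,8-bis(3-methylbut-2-en-1-yl)-4H-1,3-benzodioxine | CC(C)=CCc1cc2c(c(CC=C(C)C)c1O[Si](C)(C)C(C)(C)C)OC(c1ccc(O[Si](C)(C)C(C)(C)C)cc1O[Si](C)(C)C(C)(C)C)OC2=C | intermediate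
13 | ring-opened O-aryl oxocarbenium ion bearing the free enol (cation of the ion pair; counter-ion is the conjugate base of the chiral acid) | CC(C)=CCc1cc(C(O)=C)c([O+]=Cc2ccc(O[Si](C)(C)C(C)(C)C)cc2O[Si](C)(C)C(C)(C)C)c(CC=C(C)C)c1O[Si](C)(C)C(C)(C)C | intermediate
14 | (2S)-2-[2,4-bis(tert-butyldimethylsilyloxy)phenyl]-7-(tert-butyldimethylsilyloxy)-6,8-bis(3-methylbut-2-en-1-yl)-2,3-dihydro-4H-chromen-4-one | CC(C)=CCc1cc2c(c(CC=C(C)C)c1O[Si](C)(C)C(C)(C)C)O[C@H](c1ccc(O[Si](C)(C)C(C)(C)C)cc1O[Si](C)(C)C(C)(C)C)CC2=O | intermediate
15 | (2S)-2-(2,4-dihydroxyphenyl)-7-hydroxy-6,8-bis(3-methylbut-2-en-1-yl)-2,3-dihydro-4H-chromen-4-one | CC(C)=CCc1cc2c(c(CC=C(C)C)c1O)O[C@H](c1ccc(O)cc1O)CC2=O | target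

**Step count and risks**
Total steps: 10. Longest linear sequence: 9 steps (steps 1, 2, 3, 4, 5, 7, 8, 9, 10); step 6 is the side branch.

Steps most likely to fail:

1. Step 9. Facial discrimination in the oxocarbenium/enol ion pair may be poor, turnover may be slow, or the acid may protonate a prenyl alkene or hydrolyse the vinyl acetal with adventitious water. Fallback, setting out from 12: the established Petasis–Ferrier rearrangement with an achiral Lewis acid (Me2AlCl, CH2Cl2, −78 °C) should give the racemic silyl-protected flavanone F1, whose enantiomers would be separated by preparative HPLC on a polysaccharide chiral stationary phase; the (2S)-enantiomer is 14, where the route is rejoined. Stereocontrol thus changes from asymmetric catalysis to resolution.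

2. Step 8. The electron-rich aryl acetal may ionise prematurely under the Lewis-acidic titanium by-products at 65 °C, which would give racemic rearrangement or decomposition, or the vinyl acetal may hydrolyse during isolation. Fallback, setting out from 7 and giving up the vinyl acetal: MeLi (3.2 equiv, THF, −78 to 0 °C) should convert the acid into the methyl ketone 1-[4-(tert-butyldimethylsilyloxy)-2-hydroxy-3,5-bis(3-methylbut-2-en-1-yl)phenyl]ethanone F2. A Kabbe-type condensation of F2 with aldehyde 9 (pyrrolidine, toluene/EtOH, rt to 50 °C) should give the racemic silyl-protected flavanone F1, which is resolved as above to rejoin the route at 14.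

3. Step 3. Oxidative addition at the C3 bromide, flanked by two silyloxy groups, may be incomplete (mono-coupling), or some γ-coupling may give reverse-prenyl isomers. Fallback, setting out from 1 and replacing cross-coupling by electrophilic aromatic substitution: prenylation with 2-methylbut-3-en-2-ol and BF3·OEt2 (dioxane, rt) should give, after separation from mono-prenylated material, methyl 2,4-dihydroxy-3,5-bis(3-methylbut-2-en-1-yl)benzoate F3, which is saponified (KOH, MeOH/H2O, 60 °C, then cold dilute HCl) to rejoin the route at 5.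

**Further compounds**
F1 | step 9 | racemic 2-[2,4-bis(tert-butyldimethylsilyloxy)phenyl]-7-(tert-butyldimethylsilyloxy)-6,8-bis(3-methylbut-2-en-1-yl)-2,3-dihydro-4H-chromen-4-one | CC(C)=CCc1cc2c(c(CC=C(C)C)c1O[Si](C)(C)C(C)(C)C)OC(c1ccc(O[Si](C)(C)C(C)(C)C)cc1O[Si](C)(C)C(C)(C)C)CC2=O
F2 | step 8 | 1-[4-(tert-butyldimethylsilyloxy)-2-hydroxy-3,5-bis(3-methylbut-2-en-1-yl)phenyl]ethanone | CC(=O)c1cc(CC=C(C)C)c(O[Si](C)(C)C(C)(C)C)c(CC=C(C)C)c1O
F3 | step 3 | methyl 2,4-dihydroxy-3,5-bis(3-methylbut-2-en-1-yl)benzoate | COC(=O)c1cc(CC=C(C)C)c(O)c(CC=C(C)C)c1O
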